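**Strategy.** Both C-prenyl groups are disconnected at their aryl–CH2 bonds (C6–CH2 on ring A, C3'–CH2 on ring B). Each of these ring carbons lies ortho to a phenolic oxygen (O5 and O4'), the signature of an aromatic Claisen shift of an aryl 1,1-dimethylallyl ether; O5 has only C6 open because C4a is substituted, and C3'/C5' are equivalent. A single thermal operation on the 5,4'-bis(2-methylbut-3-en-2-yl) ether of O7-MOM-protected (S)-naringenin should therefore form both C–C bonds and both trisubstituted alkenes and release both phenols, while the C2 stereocentre, bought with (S)-naringenin, is simply carried through. Mild methanolysis of the O7 acetal then delivers the target.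

Key step: step 4

Assumption: (S)-naringenin of high enantiomeric purity is taken as purchasable (upgraded by preparative chiral chromatography if needed), and in step 4 the ring-A shift is assumed to precede the ring-B shift for bookkeeping only, since both orders converge on the same product.

Step 1
Reactants: 1 2-methylbut-3-en-2-ol
Product: 3 tert-butyl 2-methylbut-3-en-2-yl carbonate, via lithium 2-methylbut-3-en-2-olate 2 (not isolated)
Conditions: n-BuLi (1.05 equiv), THF, −78 → 0 °C; Boc2O, 0 °C → rt; H2O
Reagents that add atoms: di-tert-butyl dicarbonate, CC(C)(C)OC(=O)OC(=O)OC(C)(C)C; n-butyllithium, [Li]CCCC (supplies only the lithium of 2)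
Why: Deprotonation of the tertiary alcohol and O-acylation of the lithium alkoxide with Boc2O is a standard mixed-carbonate synthesis (alkoxide acylation) that involves no stereocentre.

Step 2
Reactants: 4 (S)-naringenin [(2S)-5,7,4'-trihydroxyflavanone]
Product: 5 (2S)-5,4'-dihydroxy-7-(methoxymethoxy)flavanone
Conditions: MOMCl (1.05 equiv), i-Pr2NEt (1.2 equiv), THF, 0 °C
Reagents that add atoms: chloromethyl methyl ether, COCCl
Why: Williamson-type MOM ether formation should be selective for the 7-OH, which is para to the C4 carbonyl and the most acidic phenol, whereas the 5-OH is locked in a hydrogen bond to C4=O and the less acidic 4'-OH reacts more slowly with one equivalent of MOMCl; a hindered amine at 0 °C should not open the pyranone ring, so C2 is untouched.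

Step 3
Reactants: 5 (2S)-5,4'-dihydroxy-7-(methoxymethoxy)flavanone; 3 tert-butyl 2-methylbut-3-en-2-yl carbonate
Product: 7 (2S)-7-(methoxymethoxy)-5,4'-bis(2-methylbut-3-en-2-yloxy)flavanone, via 4'-mono(1,1-dimethylallyl) ether 6 (not isolated)
Conditions: 3 (2.5 equiv), Pd(PPh3)4 (5 mol %), 4 Å MS, THF, 0 °C → rt, quenched at full conversion
Reagents that add atoms: none
Why: In this decarboxylative Tsuji–Trost O-allylation, Pd(0) ionises 3 to the η3-1,1-dimethylallyl complex and tert-butoxide, which deprotonates first the free 4'-OH and then the hydrogen-bonded 5-OH, and each phenoxide attacks the more substituted allyl terminus under kinetic control to give the tertiary ether without external base, so C2 is not exposed to epimerising conditions.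

Step 4
Reactants: 7 (2S)-7-(methoxymethoxy)-5,4'-bis(2-methylbut-3-en-2-yloxy)flavanone
Product: 11 (2S)-5,4'-dihydroxy-7-(methoxymethoxy)-6,3'-bis(3-methylbut-2-en-1-yl)flavanone, via ring-A cyclohexadienone 8 (not isolated), via mono-rearranged 5-phenol 9 (not isolated), via ring-B cyclohexadienone 10 (not isolated)
Conditions: degassed PhMe (0.02 M), base-washed sealed tube, 120–130 °C
Reagents that add atoms: none
Why: Each aryl 2-methylbut-3-en-2-yl ether should undergo a concerted, chair-like [3,3] sigmatropic shift in which the vinyl CH2 terminus bonds to the ring carbon ortho to oxygen (C6 from O5, C3' from O4') as the O–C(CH3)2 bond breaks, giving 6-allylcyclohexa-2,4-dienones (8, 10) that enolise to the phenols, so that the former ether carbon becomes the (CH3)2C= end of a normal prenyl group. The closest known reaction is the aromatic Claisen rearrangement of aryl 1,1-dimethylallyl ethers to ortho-prenylphenols, which runs well below the temperature needed for simple allyl aryl ethers because of the gem-dimethyl substitution. No ring is closed and no lasting stereocentre is created, because the sp3 ring carbons of the dienones disappear on tautomerisation, and C2 is a spectator that neutral, aprotic, base-free conditions should leave intact. Regiochemistry is set by the substrate: O5 has C4a blocked and only C6 open, enolisation of the C6-H dienone (driven by aromatisation and the O5–H···O=C4 hydrogen bond) should outrun an onward Cope shift to C8, and C3' and C5' are interconverted by rotation about the C2–C1' bond. The selectivity required is the pericyclic shift over heterolysis of the tertiary allylic C–O bonds (loss of isoprene, or chroman closure of the products), which is why a non-polar solvent, acid-free glassware, exclusion of air and the lowest effective temperature are specified.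

Step 5
Reactants: 11 (2S)-5,4'-dihydroxy-7-(methoxymethoxy)-6,3'-bis(3-methylbut-2-en-1-yl)flavanone
Product: 12 (2S)-5,7,4'-trihydroxy-6,3'-bis(3-methylbut-2-en-1-yl)flavanone
Conditions: conc. HCl (cat.), MeOH, rt → 40 °C
Reagents that add atoms: none
Why: Acid-catalysed transacetalisation (MOM ether methanolysis) should free the 7-OH, and dilute acid at or below 40 °C is expected to leave the ortho-prenylphenol units uncyclised and not to epimerise C2.

**Compound list**

1 | 2-methylbut-3-en-2-ol | CC(C)(O)C=C | starting material
2 | lithium 2-methylbut-3-en-2-olate | [Li+].[O-]C(C)(C)C=C | intermediate (not isolated)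
3 | tert-butyl 2-methylbut-3-en-2-yl carbonate | C=CC(C)(C)OC(=O)OC(C)(C)C | intermediate
4 | (S)-naringenin, (2S)-5,7,4'-trihydroxyflavanone | Oc1ccc([C@@H]2CC(=O)c3c(cc(O)cc3O)O2)cc1 | starting material
5 | (2S)-5,4'-dihydroxy-7-(methoxymethoxy)flavanone | Oc1ccc([C@@H]2CC(=O)c3c(cc(OCOC)cc3O)O2)cc1 | intermediate
6 | (2S)-5-hydroxy-7-(methoxymethoxy)-4'-(2-methylbut-3-en-2-yloxy)flavanone | C=CC(C)(C)Oc1ccc([C@@H]2CC(=O)c3c(cc(OCOC)cc3O)O2)cc1 | intermediate (not isolated)
7 | (2S)-7-(methoxymethoxy)-5,4'-bis(2-methylbut-3-en-2-yloxy)flavanone | C=CC(C)(C)Oc1ccc([C@@H]2CC(=O)c3c(cc(OCOC)cc3OC(C)(C)C=C)O2)cc1 | intermediate (key-step precursor)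
8 | ring-A cyclohexa-2,4-dienone: (2S)-7-(methoxymethoxy)-6-(3-methylbut-2-en-1-yl)-2-[4-(2-methylbut-3-en-2-yloxy)phenyl]-2,3-dihydro-4H-chromene-4,5(6H)-dione, C6 configuration undefined | C=CC(C)(C)Oc1ccc([C@@H]2CC(=O)C3=C(C=C(OCOC)C(CC=C(C)C)C3=O)O2)cc1 | intermediate (not isolated)
9 | (2S)-5-hydroxy-7-(methoxymethoxy)-6-(3-methylbut-2-en-1-yl)-4'-(2-methylbut-3-en-2-yloxy)flavanone | C=CC(C)(C)Oc1ccc([C@@H]2CC(=O)c3c(cc(OCOC)c(CC=C(C)C)c3O)O2)cc1 | intermediate (not isolated)
10 | ring-B cyclohexa-2,4-dienone: (2S)-5-hydroxy-7-(methoxymethoxy)-6-(3-methylbut-2-en-1-yl)-2-[3-(3-methylbut-2-en-1-yl)-4-oxocyclohexa-1,5-dien-1-yl]chroman-4-one, ring-B sp3 carbon undefined | CC(C)=CCC1C=C([C@@H]2CC(=O)c3c(cc(OCOC)c(CC=C(C)C)c3O)O2)C=CC1=O | intermediate (not isolated)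
11 | (2S)-5,4'-dihydroxy-7-(methoxymethoxy)-6,3'-bis(3-methylbut-2-en-1-yl)flavanone | CC(C)=CCc1cc([C@@H]2CC(=O)c3c(cc(OCOC)c(CC=C(C)C)c3O)O2)ccc1O | intermediate (key-step product)
12 | (2S)-5,7,4'-trihydroxy-6,3'-bis(3-methylbut-2-en-1-yl)flavanone | CC(C)=CCc1cc([C@@H]2CC(=O)c3c(cc(O)c(CC=C(C)C)c3O)O2)ccc1O | target

**Totals.** Total step count: 5. Longest linear sequence: 4 steps (4 → 5 → 7 → 11 → 12); step 1 is a one-step branch that joins at step 3.

**Steps most likely to fail**

1. Step 3. The hydrogen-bonded, peri-hindered 5-hydroxyl may etherify incompletely, Pd may re-ionise the tertiary ether and isomerise it to the linear prenyl ether, or the electron-rich ring A may be C-allylated. Fallback, from 5 back to 7: copper-catalysed propargylic etherification of both phenols with 3-chloro-3-methylbut-1-yne (DBU, CuCl2 cat., MeCN, 0 °C), which proceeds through a copper allenylidene, cannot give a linear isomer and tolerates hindered, weakly nucleophilic phenols, should give (2S)-7-(methoxymethoxy)-5,4'-bis(2-methylbut-3-yn-2-yloxy)flavanone F1. Semihydrogenation of both alkynes over Lindlar catalyst (H2, quinoline, EtOAc, rt) then gives 7.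

2. Step 4. Heterolysis of the tertiary allylic ethers with loss of the C5 unit may compete with the sigmatropic shift, the ring-A group may migrate onward to C8, or C2 may epimerise thermally. Fallback, from 5 back to 11: Mitsunobu etherification of the 4'- and 5-hydroxyls with allyl alcohol (PPh3, DIAD, THF, 0 °C → rt) should give (2S)-5,4'-bis(allyloxy)-7-(methoxymethoxy)flavanone F2, whose primary ethers cannot ionise. Aromatic Claisen rearrangement (Eu(fod)3 cat., PhCl, 80 °C for the chelation-assisted ring-A ether, then 180–190 °C for the ring-B ether) should give (2S)-6,3'-diallyl-5,4'-dihydroxy-7-(methoxymethoxy)flavanone F3. Double olefin cross-metathesis with 2-methylbut-2-ene (Grubbs second-generation catalyst, CH2Cl2, 40 °C) then turns both allyl groups into prenyl groups and gives 11. The higher temperature of this variant makes an enantiopurity check necessary.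

3. Step 5. Acid may close the prenyl side chains onto the neighbouring phenols (chroman formation) or add solvent across the trisubstituted alkenes during acetal cleavage. Fallback, from 4 to 12, with a fluoride-labile group at O7 so that no acid is used after the prenyl groups are in place: selective silylation of the most acidic 7-OH (TIPSCl, imidazole, DMF, 0 °C) should give (2S)-5,4'-dihydroxy-7-(triisopropylsilyloxy)flavanone F4. Palladium-catalysed etherification with 3 as in step 3 should give (2S)-5,4'-bis(2-methylbut-3-en-2-yloxy)-7-(triisopropylsilyloxy)flavanone F5. The double Claisen rearrangement as in step 4 should give (2S)-5,4'-dihydroxy-6,3'-bis(3-methylbut-2-en-1-yl)-7-(triisopropylsilyloxy)flavanone F6. Buffered desilylation (TBAF, AcOH, THF, 0 °C) then gives 12.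

**Further compounds**

F1 | step 3 | (2S)-7-(methoxymethoxy)-5,4'-bis(2-methylbut-3-yn-2-yloxy)flavanone | C#CC(C)(C)Oc1ccc([C@@H]2CC(=O)c3c(cc(OCOC)cc3OC(C)(C)C#C)O2)cc1
F2 | step 4 | (2S)-5,4'-bis(allyloxy)-7-(methoxymethoxy)flavanone | C=CCOc1ccc([C@@H]2CC(=O)c3c(cc(OCOC)cc3OCC=C)O2)cc1
F3 | step 4 | (2S)-6,3'-diallyl-5,4'-dihydroxy-7-(methoxymethoxy)flavanone | C=CCc1cc([C@@H]2CC(=O)c3c(cc(OCOC)c(CC=C)c3O)O2)ccc1O
F4 | step 5 | (2S)-5,4'-dihydroxy-7-(triisopropylsilyloxy)flavanone | Oc1ccc([C@@H]2CC(=O)c3c(cc(O[Si](C(C)C)(C(C)C)C(C)C)cc3O)O2)cc1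
F5 | step 5 | (2S)-5,4'-bis(2-methylbut-3-en-2-yloxy)-7-(triisopropylsilyloxy)flavanone | C=CC(C)(C)Oc1ccc([C@@H]2CC(=O)c3c(cc(O[Si](C(C)C)(C(C)C)C(C)C)cc3OC(C)(C)C=C)O2)cc1
F6 | step 5 | (2S)-5,4'-dihydroxy-6,3'-bis(3-methylbut-2-en-1-yl)-7-(triisopropylsilyloxy)flavanone | CC(C)=CCc1cc([C@@H]2CC(=O)c3c(cc(O[Si](C(C)C)(C(C)C)C(C)C)c(CC=C(C)C)c3O)O2)ccc1O
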